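## The problem

The target is the 4'-O-acetate of an 8α-acyloxy germacranolide. Its ten-membered carbocycle (C1–C10) carries two ring-trans trisubstituted alkenes: C1=C10 (E, with the C14 methyl) and C4=C5 (the C15 hydroxymethyl cis to C6, hence Z by the CIP rules). The carbocycle is trans-fused at C6/C7 to an α-methylene-γ-butyrolactone (O–C6, C7, C11=C13, C12=O), and C8 bears an acrylate-type ester.

Three contiguous stereocentres lie on the ring: C6 (R), C7 (R) and C8 (S). A fourth, C3' (R), sits in the acyl side chain, too far away to be steered by the ring, so it needs its own source of chirality. Within the ring triad C6 is the natural controller: C7 is its neighbour across the lactone, and C8 can be set relative to C7 in the event that joins them.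

The ten-membered ring is costly to close. Its 1,5-diene undergoes Cope rearrangement on heating and transannular cyclisation under acid, so closure must be late and mild, with both alkene geometries fixed beforehand.

Several groups will not survive rough treatment:
- the α-methylene lactone and the 2-substituted acrylate are Michael acceptors;
- a free O8 alcohol can translactonise to the 8,12-olide under base;
- the secondary allylic 3'-hydroxyl next to the primary acetate invites acetyl migration and γ-lactonisation;
- the acetate and the allylic C15 alcohol exclude hydride, strong base and hydrogenation at the end.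

The enabling feature is the array C13=C11(C12=O)–C7–C8–O8. This is a homoallylic alcohol whose alkene is the exocyclic methylene of the lactone ring. It is therefore the allyl-transposed adduct of a C13-metallated 3-methylbutenolide (allyl unit C13–C11=C7 inside the lactone ring) and a C8 aldehyde. Because C7–C8 is a bond of the carbocycle, this γ-allylation can close the ten-membered ring, create C7 and C8 and unveil the methylene lactone in one operation.

## Retrosynthesis

**Side chain off (O8–C1').** Target 31 is traced to its bis-silyl ether 30 and then cut at the C8 ester into macrocyclic alcohol 21 and acid 28. The side chain has its own stereocentre and the most fragile functionality, so it should arrive last and complete. Acylating before ring closure would put a second acrylate and an acetate through the organometallic steps. Alcohol 21 carries O15 as a TBS ether and acid 28 carries O3' as a TBS ether, so one fluoride treatment finishes the synthesis. The forward reaction must acylate a hindered secondary alcohol faster than base can translactonise it, and the deprotection must not move the acetate.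

**Ring bond C7–C8 (key cut).** Alcohol 21 is opened between C7 and C8 to the bromomethylbutenolide aldehyde 19. The neighbouring cuts (C5–C6, C4=C5, C1–C2) all leave the methylene lactone to be built afterwards on a sensitive cyclodecadiene. This cut creates it during the closure and sets two stereocentres from one. Precursor 19 has a single stereocentre (C6) and no exocyclic alkene. The forward step must react at the γ-carbon C7, must be intramolecular, and must translate C6 into C7 (trans) and C8 (anti).

**Butenolide (C7=C11 and O6–C12).** Aldehyde 19 comes from alcohol 18 and its PMB ether 17 by oxidation-state changes at C8. These are placed late because the β,γ-unsaturated aldehyde is labile. Butenolide 17 is cut at the C7=C11 alkene (ring-closing metathesis) to acrylate 16, and 16 at the ester to divinyl carbinol 14 and 2-(bromomethyl)acrylic acid 15. Acid 15 is commercial and already contains C11, C12, C13 and the bromine, so no allylic bromination of a polyene is needed. The forward metathesis must engage only the terminal vinyl group and the acrylate.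

**C6–C7 and C5–C6.** Carbinol 14 is cut at C6–C7 to enal 13 and a vinyl nucleophile, and 13 at C5–C6 to alkenyl iodide 11 and a formyl donor. This is the only asymmetric step on the main line. The alternative of adding the C5 alkenyl metal to acrolein would leave a small, poorly differentiated aldehyde to the chiral catalyst. The forward reaction must deliver vinyl to the Si face of a Z-trisubstituted enal.

**C3–C4 and the C4=C5 geometry.** Iodide 11 is the silyl ether of iodo alcohol 10, which is cut at C3–C4 into homoallylic bromide 6 and propargyl alcohol 7. Anti-carbomagnesiation of the propargylic alkoxide puts the chain on C4 and the metal (then iodine) on C5 cis to C15. This fixes the C4=C5 geometry in the step that makes the bond, which an olefination would not guarantee for this trisubstituted alkene.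

**C1–C2, C10–C14 and the C1=C10 geometry.** Bromide 6 comes from alcohol 5, and 5 from alkyne 2 by syn-methylalumination (C14 and the E alkene) and opening of ethylene oxide by the alkenylalanate (C2–C3). Alkyne 2 is the PMB ether of but-3-yn-1-ol 1. The PMB group is chosen because it comes off oxidatively beside a TBS ether, an allylic bromide and a butenolide.

**Side-chain acid.** Acid 28 is cut at C1'–C2' to terminal alkyne 27 and carbon monoxide (Markovnikov hydroxycarbonylation). Alkyne 27 goes back through monoacetate 26 and diol 25 to acetonide 24, and 24 by one-carbon homologation to (R)-solketal 22. The chiral pool fixes C3' without relying on an asymmetric Morita–Baylis–Hillman reaction, and the acetate is in place before the carboxyl group appears, so the hydroxy acid can never lactonise.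

## Roads not taken

**Alternative 1: enolate-triggered Grob fragmentation.** The cut restores the C5–C10 bond, so the cyclodecadiene derives from the trans-decalin lactone A1 (1β-mesylate, C15 silyl enol ether, O8 PMB ether). In the forward step Bu4NF frees the C15 aldehyde enolate, which breaks C5–C10 and expels the mesylate to give the enal lactone A2.
- Merits: no macrocyclisation entropy; both ring alkene geometries follow stereospecifically from the antiperiplanar decalin bonds; C6, C7 and C8 are set on a rigid bicycle. In these respects it is better than the chosen plan.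
- Weak points: A1 needs six stereocentres, three of which (C1, C5, C10) are destroyed. A2 has a saturated C11, so the lactone must be α-methylenated with strong base on a cyclodecadiene that also carries an enal. C15 must be reduced back, and the PMB ether removed oxidatively from the sensitive diene.
- Comparison: the chosen plan sets the alkene geometries by carbometalation, which is equally dependable, and has the methylene lactone appear during ring closure, so nothing but acylation and desilylation follows the macrocycle.

**Alternative 2: vinyl iodide–aldehyde closure at C5–C6 with lactonisation.** The cut is C5–C6 plus the lactone C–O bond, leading to the acyclic iodo aldehyde ester A3. CrCl2 with catalytic NiCl2 would give the alkenylchromium species, which adds to the C6 aldehyde; the alkoxide then closes onto the C12 ester to give lactone A4.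
- Merits: this Ni/Cr closure is among the most dependable medium-ring carbon–carbon closures and tolerates almost any functionality. Here it is stronger than the indium closure, which is stretched to a new ring size.
- Weak points: C6 is created in the macrocyclisation next to an epimerisable C7 aldehyde stereocentre. C7 and C8 must be built beforehand by acyclic asymmetric chemistry. A4 lacks C13, so methylenation must follow on the macrocycle. O8 and O15 carry the same silyl group and would have to be differentiated again.
- Comparison: the chosen plan offsets the less proven closure with a precursor that has one stereocentre instead of two and with no lactone functionalisation after closure.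

**Alternative 3: Still–Gennari macro-olefination at C4=C5.** The cut is the C4=C5 alkene, giving the phosphonate aldehyde A5. KN(SiMe3)2 with 18-crown-6 would form the phosphonate anion, which condenses with the C5 aldehyde to give the ring ester A6 with the C15 ester cis to C6.
- Merits: all three ring stereocentres are secured before closure by well-understood acyclic methods, so nothing depends on macrocyclic stereocontrol. This is a real advantage over the chosen plan.
- Weak points: the olefination must form a ring-trans trisubstituted alkene in a ten-membered ring, where both rate and geometric selectivity are doubtful. The C5 aldehyde is α-alkoxy and β-branched and is exposed to a strong base. A6 still needs oxidation of the C12 arm, lactonisation, methylenation and ester reduction.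
- Comparison: the chosen plan is much shorter after ring closure and fixes the C4=C5 geometry in an acyclic, stereospecific step.

Key step: step 12

Assumption: germacrane numbering is used (C1–C15, lactone carbonyl C12, exocyclic methylene C13, side chain C1'–C4'); (−)-MIB is (2S)-3-exo-morpholinoisoborneol; (R)-solketal, ethylene oxide and the ligands are bought.

## Route

Step 1
Reactants: 1 but-3-yn-1-ol
Product: 2 1-[(but-3-yn-1-yloxy)methyl]-4-methoxybenzene
Conditions: NaH, PMBCl, Bu4NI (cat.), THF/DMF, 0 °C → rt
Reagents that add atoms: 4-methoxybenzyl chloride, COc1ccc(CCl)cc1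
Why: Williamson etherification of the primary alkoxide; one equivalent of NaH does not touch the alkyne C–H.

Step 2
Reactants: 2 1-[(but-3-yn-1-yloxy)methyl]-4-methoxybenzene
Product: 5 (E)-6-[(4-methoxybenzyl)oxy]-4-methylhex-3-en-1-ol, via alkenyldimethylalane 3 (not isolated), via lithium alkenylalanate 4 (not isolated)
Conditions: AlMe3, Cp2ZrCl2 (20 mol%), CH2Cl2, 0 °C → rt; evaporate, hexane; n-BuLi, 0 °C; ethylene oxide, THF, −30 °C → rt
Reagents that add atoms: trimethylaluminium, C[Al](C)C; ethylene oxide, C1CO1
Why: Negishi zirconium-catalysed methylalumination adds methyl and aluminium syn with aluminium on the terminal carbon, which fixes C14 and the E C1=C10 alkene. The derived lithium alanate opens ethylene oxide with retention at the alkenyl carbon and so adds C2 and C3.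

Step 3
Reactants: 5 (E)-6-[(4-methoxybenzyl)oxy]-4-methylhex-3-en-1-ol
Product: 6 1-({[(E)-6-bromo-3-methylhex-3-en-1-yl]oxy}methyl)-4-methoxybenzene
Conditions: CBr4, PPh3, 2,6-lutidine, CH2Cl2, 0 °C
Reagents that add atoms: carbon tetrabromide, BrC(Br)(Br)Br
Why: Appel bromination of a primary alcohol under neutral conditions; the PMB ether and the trisubstituted alkene are inert.

Step 4
Reactants: 6 1-({[(E)-6-bromo-3-methylhex-3-en-1-yl]oxy}methyl)-4-methoxybenzene; 7 prop-2-yn-1-ol (propargyl alcohol)
Product: 10 (5E)-2-[(Z)-iodomethylidene]-8-[(4-methoxybenzyl)oxy]-6-methyloct-5-en-1-ol, via Grignard reagent 8 (not isolated), via cyclic alkenylmagnesium alkoxide 9 (not isolated)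
Conditions: Mg, THF, rt; 7/MeMgCl (1:1), CuI (15 mol%), THF–Et2O, −10 °C → rt; I2, −40 → 0 °C
Reagents that add atoms: iodine, II
Why: Copper-catalysed anti-carbomagnesiation of a propargylic alkoxide: the alkyl group adds to C4 and magnesium ends on C5 inside a five-membered chelate, cis to the CH2O group. Iodinolysis with retention gives the iodide with C5–I cis to C15; homoprenyl-type Grignard reagents are known partners.

Step 5
Reactants: 10 (5E)-2-[(Z)-iodomethylidene]-8-[(4-methoxybenzyl)oxy]-6-methyloct-5-en-1-ol
Product: 11 tert-butyl({(5E)-2-[(Z)-iodomethylidene]-8-[(4-methoxybenzyl)oxy]-6-methyloct-5-en-1-yl}oxy)dimethylsilane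
Conditions: TBSCl, imidazole, CH2Cl2, 0 °C → rt
Reagents that add atoms: tert-butyldimethylsilyl chloride, CC(C)(C)[Si](C)(C)Cl
Why: Routine silylation of a primary allylic alcohol; it blocks O15 so that the later C6 aldehyde cannot close to a lactol or furan.

Step 6
Reactants: 11 tert-butyl({(5E)-2-[(Z)-iodomethylidene]-8-[(4-methoxybenzyl)oxy]-6-methyloct-5-en-1-yl}oxy)dimethylsilane
Product: 13 (2Z,6E)-3-{[(tert-butyldimethylsilyl)oxy]methyl}-9-[(4-methoxybenzyl)oxy]-7-methylnona-2,6-dienal, via alkenyllithium 12 (not isolated)
Conditions: t-BuLi (2.1 equiv), Et2O, −78 °C; DMF, −78 → 0 °C; aq. NH4Cl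
Reagents that add atoms: N,N-dimethylformamide, CN(C)C=O
Why: Iodine–lithium exchange in cold ether is faster than any attack on the ethers and the alkenyllithium keeps its geometry (no THF, no warming, so no 1,4 O→C silyl shift). Formylation with DMF gives the Z enal on work-up.

Step 7
Reactants: 13 (2Z,6E)-3-{[(tert-butyldimethylsilyl)oxy]methyl}-9-[(4-methoxybenzyl)oxy]-7-methylnona-2,6-dienal
Product: 14 (3S,4Z,8E)-5-{[(tert-butyldimethylsilyl)oxy]methyl}-11-[(4-methoxybenzyl)oxy]-9-methylundeca-1,4,8-trien-3-ol
Conditions: (CH2=CH)2Zn [from CH2=CHMgBr, ZnCl2, 1,4-dioxane], (−)-MIB (10 mol%), toluene, −30 → 0 °C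
Reagents that add atoms: divinylzinc, C=C[Zn]C=C
Why: Amino-alcohol-catalysed addition of an alkenylzinc to an aldehyde. The zinc alkoxide of (−)-MIB should deliver vinyl to the Si face of sp2-substituted aldehydes, which gives the 3S carbinol (C6, the stereocentre that later controls C7 and C8).

Step 8
Reactants: 14 (3S,4Z,8E)-5-{[(tert-butyldimethylsilyl)oxy]methyl}-11-[(4-methoxybenzyl)oxy]-9-methylundeca-1,4,8-trien-3-ol; 15 2-(bromomethyl)prop-2-enoic acid
Product: 16 (3S,4Z,8E)-5-{[(tert-butyldimethylsilyl)oxy]methyl}-11-[(4-methoxybenzyl)oxy]-9-methylundeca-1,4,8-trien-3-yl 2-(bromomethyl)prop-2-enoate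
Conditions: DIC, DMAP (5 mol%), CH2Cl2, −10 → 0 °C
Reagents that add atoms: none
Why: Steglich esterification; low temperature and only catalytic DMAP keep the allylic bromide from being quaternised and the bis-allylic carbinol from ionising, so C6 is untouched.

Step 9
Reactants: 16 (3S,4Z,8E)-5-{[(tert-butyldimethylsilyl)oxy]methyl}-11-[(4-methoxybenzyl)oxy]-9-methylundeca-1,4,8-trien-3-yl 2-(bromomethyl)prop-2-enoate
Product: 17 (5R)-3-(bromomethyl)-5-[(1Z,5E)-2-{[(tert-butyldimethylsilyl)oxy]methyl}-8-[(4-methoxybenzyl)oxy]-6-methylocta-1,5-dien-1-yl]furan-2(5H)-one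
Conditions: second-generation Grubbs catalyst RuCl2(=CHPh)(H2IMes)(PCy3) (5 mol%), CH2Cl2 (5 mM), 40 °C
Reagents that add atoms: none
Why: Ring-closing metathesis: the carbene forms at the terminal vinyl group and closes the five-membered ring onto the acrylate alkene, as known for 2-substituted acrylates of allylic alcohols. The trisubstituted C4=C5 and C1=C10 alkenes are too hindered to compete, and closure from C7 to C1 would need a trans-cycloheptene.

Step 10
Reactants: 17 (5R)-3-(bromomethyl)-5-[(1Z,5E)-2-{[(tert-butyldimethylsilyl)oxy]methyl}-8-[(4-methoxybenzyl)oxy]-6-methylocta-1,5-dien-1-yl]furan-2(5H)-one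
Product: 18 (5R)-3-(bromomethyl)-5-[(1Z,5E)-2-{[(tert-butyldimethylsilyl)oxy]methyl}-8-hydroxy-6-methylocta-1,5-dien-1-yl]furan-2(5H)-one
Conditions: DDQ, CH2Cl2/pH 7 buffer, 0 °C
Reagents that add atoms: none
Why: Oxidative PMB cleavage with DDQ; silyl ether, allylic bromide and butenolide are inert, and the neutral medium avoids base that could enolise the doubly activated C6–H.

Step 11
Reactants: 18 (5R)-3-(bromomethyl)-5-[(1Z,5E)-2-{[(tert-butyldimethylsilyl)oxy]methyl}-8-hydroxy-6-methylocta-1,5-dien-1-yl]furan-2(5H)-one
Product: 19 (5R)-3-(bromomethyl)-5-[(1Z,5E)-2-{[(tert-butyldimethylsilyl)oxy]methyl}-6-methyl-8-oxoocta-1,5-dien-1-yl]furan-2(5H)-one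
Conditions: Dess–Martin periodinane, NaHCO3, CH2Cl2, 0 °C
Reagents that add atoms: none
Why: Buffered Dess–Martin oxidation gives the β,γ-unsaturated aldehyde without moving C1=C10 into conjugation; the aldehyde is used at once.

Step 12
Reactants: 19 (5R)-3-(bromomethyl)-5-[(1Z,5E)-2-{[(tert-butyldimethylsilyl)oxy]methyl}-6-methyl-8-oxoocta-1,5-dien-1-yl]furan-2(5H)-one
Product: 21 (3aR,4S,6E,10Z,11aR)-10-{[(tert-butyldimethylsilyl)oxy]methyl}-4-hydroxy-6-methyl-3-methylidene-3a,4,5,8,9,11a-hexahydrocyclodeca[b]furan-2(3H)-one, via allylindium dibromide 20 (not isolated)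
Conditions: In powder (3 equiv), THF/H2O 3:1 (1 mM, slow addition of 19), rt
Reagents that add atoms: none
Why: Indium metal inserts into the allylic C13–Br bond to give allylindium 20, whose metal binds the C8 aldehyde oxygen; the new bond then forms at the γ-carbon C7 through a six-membered chair (In–C13–C11=C7···C8=O), which moves the alkene to C11=C13 and unveils the α-methylene lactone as C7–C8 closes the carbocycle. The closest known reaction type is the aqueous Barbier γ-allylation of aldehydes by 3-(bromomethyl)butenolides and 2-(bromomethyl)acrylates with In, Zn or CrCl2, and metal-mediated intramolecular allylations are an established way to close germacrane rings. The ten-membered ring closes by a 10-exo-trig addition to the aldehyde. C7 is controlled by C6: the aldehyde adds to the butenolide face opposite the C5 alkenyl group, giving the trans lactone, which the two ring-trans alkenes should span without strain. C8 is controlled by the chair: C6 is trans to C13 across C7=C11 (an E-type allylmetal locked by the lactone ring) and sits pseudo-equatorial together with the aldehyde chain C9, which places O8 anti to C6 and gives 8S. The step needs γ- over α-attack (the cyclic transition state secures it; α-attack would also require a twelve-membered ring), ring closure over oligomerisation (slow addition at high dilution onto excess metal) and survival of the O8 alkoxide (water protonates it at once, so it cannot translactonise to the 8,12-olide).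

Step 13
Reactants: 22 (R)-(2,2-dimethyl-1,3-dioxolan-4-yl)methanol ((R)-solketal)
Product: 24 (R)-4-ethynyl-2,2-dimethyl-1,3-dioxolane, via aldehyde 23 (not isolated)
Conditions: (COCl)2, DMSO, Et3N, CH2Cl2, −78 °C; crude 23, MeC(O)C(N2)P(O)(OMe)2, K2CO3, MeOH, 0 °C → rt
Reagents that add atoms: dimethyl (1-diazo-2-oxopropyl)phosphonate, COP(=O)(OC)C(=[N+]=[N-])C(C)=O
Why: Swern oxidation followed by Ohira–Bestmann (Seyferth–Gilbert) homologation of the crude aldehyde. The stereocentre comes from the chiral pool and this α-alkoxy aldehyde is known to pass through K2CO3/MeOH with little racemisation.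

Step 14
Reactants: 24 (R)-4-ethynyl-2,2-dimethyl-1,3-dioxolane
Product: 25 (R)-but-3-yne-1,2-diol
Conditions: Dowex 50W (H+), MeOH/H2O, rt
Reagents that add atoms: none
Why: Acid-catalysed acetonide hydrolysis; the stereocentre is not involved.

Step 15
Reactants: 25 (R)-but-3-yne-1,2-diol
Product: 26 (R)-2-hydroxybut-3-yn-1-yl acetate
Conditions: AcCl, 2,4,6-collidine, CH2Cl2, −78 °C
Reagents that add atoms: acetyl chloride, CC(=O)Cl
Why: Acylation with AcCl and a hindered pyridine base at low temperature differentiates the primary from the secondary propargylic hydroxyl.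

Step 16
Reactants: 26 (R)-2-hydroxybut-3-yn-1-yl acetate
Product: 27 (R)-2-[(tert-butyldimethylsilyl)oxy]but-3-yn-1-yl acetate
Conditions: TBSOTf, 2,6-lutidine, CH2Cl2, −78 °C
Reagents that add atoms: tert-butyldimethylsilyl trifluoromethanesulfonate, CC(C)(C)[Si](C)(C)OS(=O)(=O)C(F)(F)F
Why: Silylation with the triflate at −78 °C is faster than 1,2-acetyl migration, so the acetate stays on the primary oxygen.

Step 17
Reactants: 27 (R)-2-[(tert-butyldimethylsilyl)oxy]but-3-yn-1-yl acetate
Product: 28 (R)-4-acetoxy-3-[(tert-butyldimethylsilyl)oxy]-2-methylidenebutanoic acid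
Conditions: Pd(OAc)2 (2 mol%), 2-PyPPh2, CH3SO3H (cat.), CO (10 bar), H2O, acetone, 45 °C
Reagents that add atoms: carbon monoxide, [C-]#[O+]; water, O
Why: Palladium-catalysed Markovnikov hydroxycarbonylation of a terminal alkyne with a pyridylphosphine catalyst: the palladium hydride adds so that CO enters at the internal carbon, giving the 2-substituted acrylic acid directly. The stereocentre is not involved.

Step 18
Reactants: 21 (3aR,4S,6E,10Z,11aR)-10-{[(tert-butyldimethylsilyl)oxy]methyl}-4-hydroxy-6-methyl-3-methylidene-3a,4,5,8,9,11a-hexahydrocyclodeca[b]furan-2(3H)-one; 28 (R)-4-acetoxy-3-[(tert-butyldimethylsilyl)oxy]-2-methylidenebutanoic acid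
Product: 30 (3aR,4S,6E,10Z,11aR)-10-{[(tert-butyldimethylsilyl)oxy]methyl}-6-methyl-3-methylidene-2-oxo-2,3,3a,4,5,8,9,11a-octahydrocyclodeca[b]furan-4-yl (3R)-4-acetoxy-3-[(tert-butyldimethylsilyl)oxy]-2-methylidenebutanoate, via mixed anhydride 29 (not isolated)
Conditions: 2,4,6-Cl3C6H2COCl, Et3N, THF, rt; then 21, DMAP, toluene, rt
Reagents that add atoms: none
Why: Yamaguchi esterification through the mixed anhydride acylates hindered secondary alcohols; fast acylation of O8 forestalls translactonisation, and no stereocentre is changed.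

Step 19
Reactants: 30 (3aR,4S,6E,10Z,11aR)-10-{[(tert-butyldimethylsilyl)oxy]methyl}-6-methyl-3-methylidene-2-oxo-2,3,3a,4,5,8,9,11a-octahydrocyclodeca[b]furan-4-yl (3R)-4-acetoxy-3-[(tert-butyldimethylsilyl)oxy]-2-methylidenebutanoate
Product: 31 (3aR,4S,6E,10Z,11aR)-10-(hydroxymethyl)-6-methyl-3-methylidene-2-oxo-2,3,3a,4,5,8,9,11a-octahydrocyclodeca[b]furan-4-yl (3R)-4-acetoxy-3-hydroxy-2-methylidenebutanoate (CNP0219661.4)
Conditions: HF·pyridine, pyridine, THF, 0 °C → rt
Reagents that add atoms: none
Why: Buffered HF·pyridine cleaves both tert-butyldimethylsilyl ethers under mildly acidic conditions, which should leave the acetate in place (no migration as under basic fluoride) and spare the two Michael acceptors and the cyclodecadiene.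

## Compound list

1 | but-3-yn-1-ol | C#CCCO | starting material
2 | 1-[(but-3-yn-1-yloxy)methyl]-4-methoxybenzene | C#CCCOCc1ccc(OC)cc1 | intermediate
3 | dimethyl{(E)-4-[(4-methoxybenzyl)oxy]-2-methylbut-1-en-1-yl}alane | C[Al](C)/C=C(\C)CCOCc1ccc(OC)cc1 | intermediate
4 | lithium butyl(dimethyl){(E)-4-[(4-methoxybenzyl)oxy]-2-methylbut-1-en-1-yl}alanate | [Li+].CCCC[Al-](C)(C)/C=C(\C)CCOCc1ccc(OC)cc1 | intermediate
5 | (E)-6-[(4-methoxybenzyl)oxy]-4-methylhex-3-en-1-ol | OCC/C=C(\C)CCOCc1ccc(OC)cc1 | intermediate
6 | 1-({[(E)-6-bromo-3-methylhex-3-en-1-yl]oxy}methyl)-4-methoxybenzene | BrCC/C=C(\C)CCOCc1ccc(OC)cc1 | intermediate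
7 | prop-2-yn-1-ol | C#CCO | starting material
8 | {(E)-6-[(4-methoxybenzyl)oxy]-4-methylhex-3-en-1-yl}magnesium bromide | Br[Mg]CC/C=C(\C)CCOCc1ccc(OC)cc1 | intermediate
9 | 4-{(E)-6-[(4-methoxybenzyl)oxy]-4-methylhex-3-en-1-yl}-2,5-dihydro-1,2-oxamagnesole | COc1ccc(COCC/C(C)=C/CCC2=C[Mg]OC2)cc1 | intermediate
10 | (5E)-2-[(Z)-iodomethylidene]-8-[(4-methoxybenzyl)oxy]-6-methyloct-5-en-1-ol | OC/C(CC/C=C(\C)CCOCc1ccc(OC)cc1)=C\I | intermediate
11 | tert-butyl({(5E)-2-[(Z)-iodomethylidene]-8-[(4-methoxybenzyl)oxy]-6-methyloct-5-en-1-yl}oxy)dimethylsilane | CC(C)(C)[Si](C)(C)OC/C(CC/C=C(\C)CCOCc1ccc(OC)cc1)=C\I | intermediate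
12 | {(1Z,5E)-2-{[(tert-butyldimethylsilyl)oxy]methyl}-8-[(4-methoxybenzyl)oxy]-6-methylocta-1,5-dien-1-yl}lithium | CC(C)(C)[Si](C)(C)OC/C(CC/C=C(\C)CCOCc1ccc(OC)cc1)=C\[Li] | intermediate
13 | (2Z,6E)-3-{[(tert-butyldimethylsilyl)oxy]methyl}-9-[(4-methoxybenzyl)oxy]-7-methylnona-2,6-dienal | CC(C)(C)[Si](C)(C)OC/C(CC/C=C(\C)CCOCc1ccc(OC)cc1)=C\C=O | intermediate
14 | (3S,4Z,8E)-5-{[(tert-butyldimethylsilyl)oxy]methyl}-11-[(4-methoxybenzyl)oxy]-9-methylundeca-1,4,8-trien-3-ol | C=C[C@H](O)/C=C(\CO[Si](C)(C)C(C)(C)C)CC/C=C(\C)CCOCc1ccc(OC)cc1 | intermediate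
15 | 2-(bromomethyl)prop-2-enoic acid | C=C(CBr)C(=O)O | starting material
16 | (3S,4Z,8E)-5-{[(tert-butyldimethylsilyl)oxy]methyl}-11-[(4-methoxybenzyl)oxy]-9-methylundeca-1,4,8-trien-3-yl 2-(bromomethyl)prop-2-enoate | C=C[C@H](OC(=O)C(=C)CBr)/C=C(\CO[Si](C)(C)C(C)(C)C)CC/C=C(\C)CCOCc1ccc(OC)cc1 | intermediate
17 | (5R)-3-(bromomethyl)-5-[(1Z,5E)-2-{[(tert-butyldimethylsilyl)oxy]methyl}-8-[(4-methoxybenzyl)oxy]-6-methylocta-1,5-dien-1-yl]furan-2(5H)-one | O=C1O[C@H](/C=C(\CO[Si](C)(C)C(C)(C)C)CC/C=C(\C)CCOCc2ccc(OC)cc2)C=C1CBr | intermediate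
18 | (5R)-3-(bromomethyl)-5-[(1Z,5E)-2-{[(tert-butyldimethylsilyl)oxy]methyl}-8-hydroxy-6-methylocta-1,5-dien-1-yl]furan-2(5H)-one | O=C1O[C@H](/C=C(\CO[Si](C)(C)C(C)(C)C)CC/C=C(\C)CCO)C=C1CBr | intermediate
19 | (5R)-3-(bromomethyl)-5-[(1Z,5E)-2-{[(tert-butyldimethylsilyl)oxy]methyl}-6-methyl-8-oxoocta-1,5-dien-1-yl]furan-2(5H)-one | O=C1O[C@H](/C=C(\CO[Si](C)(C)C(C)(C)C)CC/C=C(\C)CC=O)C=C1CBr | intermediate
20 | allylindium dibromide from 19 (trivalent indium on C13) | O=C1O[C@H](/C=C(\CO[Si](C)(C)C(C)(C)C)CC/C=C(\C)CC=O)C=C1C[In](Br)Br | intermediate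
21 | (3aR,4S,6E,10Z,11aR)-10-{[(tert-butyldimethylsilyl)oxy]methyl}-4-hydroxy-6-methyl-3-methylidene-3a,4,5,8,9,11a-hexahydrocyclodeca[b]furan-2(3H)-one | C=C1C(=O)O[C@@H]2/C=C(\CO[Si](C)(C)C(C)(C)C)CC/C=C(\C)C[C@H](O)[C@@H]12 | intermediate
22 | (R)-(2,2-dimethyl-1,3-dioxolan-4-yl)methanol | OC[C@@H]1COC(C)(C)O1 | starting material
23 | (S)-2,2-dimethyl-1,3-dioxolane-4-carbaldehyde | O=C[C@@H]1COC(C)(C)O1 | intermediate
24 | (R)-4-ethynyl-2,2-dimethyl-1,3-dioxolane | C#C[C@@H]1COC(C)(C)O1 | intermediate
25 | (R)-but-3-yne-1,2-diol | C#C[C@@H](O)CO | intermediate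
26 | (R)-2-hydroxybut-3-yn-1-yl acetate | C#C[C@@H](O)COC(C)=O | intermediate
27 | (R)-2-[(tert-butyldimethylsilyl)oxy]but-3-yn-1-yl acetate | C#C[C@@H](O[Si](C)(C)C(C)(C)C)COC(C)=O | intermediate
28 | (R)-4-acetoxy-3-[(tert-butyldimethylsilyl)oxy]-2-methylidenebutanoic acid | C=C(C(=O)O)[C@@H](O[Si](C)(C)C(C)(C)C)COC(C)=O | intermediate
29 | (R)-4-acetoxy-3-[(tert-butyldimethylsilyl)oxy]-2-methylidenebutanoic 2,4,6-trichlorobenzoic anhydride | C=C(C(=O)OC(=O)c1c(Cl)cc(Cl)cc1Cl)[C@@H](O[Si](C)(C)C(C)(C)C)COC(C)=O | intermediate
30 | (3aR,4S,6E,10Z,11aR)-10-{[(tert-butyldimethylsilyl)oxy]methyl}-6-methyl-3-methylidene-2-oxo-2,3,3a,4,5,8,9,11a-octahydrocyclodeca[b]furan-4-yl (3R)-4-acetoxy-3-[(tert-butyldimethylsilyl)oxy]-2-methylidenebutanoate | C=C1C(=O)O[C@@H]2/C=C(\CO[Si](C)(C)C(C)(C)C)CC/C=C(\C)C[C@H](OC(=O)C(=C)[C@@H](O[Si](C)(C)C(C)(C)C)COC(C)=O)[C@@H]12 | intermediate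
31 | (3aR,4S,6E,10Z,11aR)-10-(hydroxymethyl)-6-methyl-3-methylidene-2-oxo-2,3,3a,4,5,8,9,11a-octahydrocyclodeca[b]furan-4-yl (3R)-4-acetoxy-3-hydroxy-2-methylidenebutanoate | C=C1C(=O)O[C@@H]2/C=C(\CO)CC/C=C(\C)C[C@H](OC(=O)C(=C)[C@@H](O)COC(C)=O)[C@@H]12 | target

## Step count and risks

Total step count: 19. Longest linear sequence: 14 (steps 1–12, 18, 19); the side-chain acid takes 5 steps (13–17).

**Step 12 (key step).** The strain of the forming ten-membered ring may override the chair arrangement, so that the aldehyde reacts through a boat-like geometry and facial selectivity at C8 erodes (O8 syn to C6). In addition, protonation of the allylindium by water and intermolecular addition compete with the slow ring closure. The fallback accepts the wrong C8 outcome instead of fighting it. It sets out from 19, runs the same closure to the 8-epi alcohol (3aR,4R)-isomer of 21 F1, and esterifies it with acid 28 under Mitsunobu conditions (PPh3, diisopropyl azodicarboxylate, toluene, 0 °C). This inverts C8 and comes back to the route at 30.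

**Step 7.** Enantiofacial discrimination may be poor because the transferred vinyl group is small and the enal is Z-trisubstituted, and the zinc aminoalkoxide may isomerise the enal before addition. The fallback sets out from 13. Me2Zn, trimethylsilylacetylene and the ProPhenol antipode that adds to the Si face give the silylated propargylic alcohol (3R)-1-(trimethylsilyl) enynol F2. K2CO3 in MeOH removes the silyl group to give the terminal propargylic alcohol F3. Semi-hydrogenation (H2, Pd/CaCO3 poisoned with Pb(OAc)2, quinoline) comes back to the route at 14.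

**Step 9.** Closure onto the 1,1-disubstituted acrylate may be slow, so that the carbene at C7 dimerises the terminal vinyl groups, and the allylic bromide may degrade the ruthenium carbene. The fallback sets out from 14 and carries C13 as a silyl ether through the metathesis. Esterification with 2-{[(triethylsilyl)oxy]methyl}prop-2-enoic acid F4 (from 2-(hydroxymethyl)prop-2-enoic acid, Et3SiCl and imidazole, the silyl ester being hydrolysed on work-up) gives the acrylate ester F5. The same metathesis gives the triethylsilyloxymethyl butenolide F6. PPTS in MeOH at 0 °C removes the triethylsilyl group beside the TBS ether to give the hydroxymethyl butenolide F7. CBr4/PPh3 comes back to the route at 17.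

**Step 17.** The bulky propargylic silyl ether may steer the palladium hydride so that CO enters at the terminal carbon (linear acid), and the acid co-catalyst may cause loss of the silyl group. The fallback sets out from 27 and fixes the regiochemistry before carbonylation. Hydrostannation with Bu3SnH catalysed by Mo(CO)3(CNtBu)3 places tin on the internal carbon to give the alkenylstannane F8. I2 in CH2Cl2 gives the alkenyl iodide F9. Carbonylation (Pd(OAc)2, PPh3, CO, H2O, i-Pr2NEt, DMF) comes back to the route at 28.

## Further compounds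

F1 | step 12 | (3aR,4R,6E,10Z,11aR)-10-{[(tert-butyldimethylsilyl)oxy]methyl}-4-hydroxy-6-methyl-3-methylidene-3a,4,5,8,9,11a-hexahydrocyclodeca[b]furan-2(3H)-one | C=C1C(=O)O[C@@H]2/C=C(\CO[Si](C)(C)C(C)(C)C)CC/C=C(\C)C[C@@H](O)[C@@H]12
F2 | step 7 | (3R,4Z,8E)-5-{[(tert-butyldimethylsilyl)oxy]methyl}-11-[(4-methoxybenzyl)oxy]-9-methyl-1-(trimethylsilyl)undeca-4,8-dien-1-yn-3-ol | C[Si](C)(C)C#C[C@H](O)/C=C(\CO[Si](C)(C)C(C)(C)C)CC/C=C(\C)CCOCc1ccc(OC)cc1
F3 | step 7 | (3R,4Z,8E)-5-{[(tert-butyldimethylsilyl)oxy]methyl}-11-[(4-methoxybenzyl)oxy]-9-methylundeca-4,8-dien-1-yn-3-ol | C#C[C@H](O)/C=C(\CO[Si](C)(C)C(C)(C)C)CC/C=C(\C)CCOCc1ccc(OC)cc1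
F4 | step 9 | 2-{[(triethylsilyl)oxy]methyl}prop-2-enoic acid | C=C(CO[Si](CC)(CC)CC)C(=O)O
F5 | step 9 | (3S,4Z,8E)-5-{[(tert-butyldimethylsilyl)oxy]methyl}-11-[(4-methoxybenzyl)oxy]-9-methylundeca-1,4,8-trien-3-yl 2-{[(triethylsilyl)oxy]methyl}prop-2-enoate | C=C[C@H](OC(=O)C(=C)CO[Si](CC)(CC)CC)/C=C(\CO[Si](C)(C)C(C)(C)C)CC/C=C(\C)CCOCc1ccc(OC)cc1
F6 | step 9 | (5R)-5-[(1Z,5E)-2-{[(tert-butyldimethylsilyl)oxy]methyl}-8-[(4-methoxybenzyl)oxy]-6-methylocta-1,5-dien-1-yl]-3-{[(triethylsilyl)oxy]methyl}furan-2(5H)-one | O=C1O[C@H](/C=C(\CO[Si](C)(C)C(C)(C)C)CC/C=C(\C)CCOCc2ccc(OC)cc2)C=C1CO[Si](CC)(CC)CC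
F7 | step 9 | (5R)-5-[(1Z,5E)-2-{[(tert-butyldimethylsilyl)oxy]methyl}-8-[(4-methoxybenzyl)oxy]-6-methylocta-1,5-dien-1-yl]-3-(hydroxymethyl)furan-2(5H)-one | O=C1O[C@H](/C=C(\CO[Si](C)(C)C(C)(C)C)CC/C=C(\C)CCOCc2ccc(OC)cc2)C=C1CO
F8 | step 17 | (S)-2-[(tert-butyldimethylsilyl)oxy]-3-(tributylstannyl)but-3-en-1-yl acetate | C=C([Sn](CCCC)(CCCC)CCCC)[C@@H](O[Si](C)(C)C(C)(C)C)COC(C)=O
F9 | step 17 | (S)-2-[(tert-butyldimethylsilyl)oxy]-3-iodobut-3-en-1-yl acetate | C=C(I)[C@@H](O[Si](C)(C)C(C)(C)C)COC(C)=O
A1 | alternative 1 | trans-decalin 6,12-lactone with 1β-mesylate, O8 PMB ether and C15 tert-butyldimethylsilyl enol ether | O=C1C[C@@H]2[C@@H](OCc3ccc(OC)cc3)C[C@@]4(C)[C@H](OS(C)(=O)=O)CC/C(=C\O[Si](C)(C)C(C)(C)C)[C@@H]4[C@H]2O1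
A2 | alternative 1 | ten-membered diene lactone with C15 enal and O8 PMB ether | C1C(=O)O[C@@H]2/C=C(\C=O)CC/C=C(\C)C[C@H](OCc3ccc(OC)cc3)[C@@H]12
A3 | alternative 2 | acyclic C5 alkenyl iodide with C6 aldehyde, C12 methyl ester and O8, O15 TBS ethers | COC(=O)C[C@@H](C=O)[C@@H](O[Si](C)(C)C(C)(C)C)C/C(C)=C/CC/C(CO[Si](C)(C)C(C)(C)C)=C/I
A4 | alternative 2 | ten-membered trans-fused lactone with O8 and O15 TBS ethers | C1C(=O)O[C@@H]2/C=C(\CO[Si](C)(C)C(C)(C)C)CC/C=C(\C)C[C@H](O[Si](C)(C)C(C)(C)C)[C@@H]12
A5 | alternative 3 | acyclic C4 bis(2,2,2-trifluoroethyl)phosphonate ester with C5 aldehyde, O6 PMB, O8 TBS and C12 PMB ethers | COC(=O)C(CC/C=C(\C)C[C@H](O[Si](C)(C)C(C)(C)C)[C@@H](CCOCc1ccc(OC)cc1)[C@H](OCc1ccc(OC)cc1)C=O)P(=O)(OCC(F)(F)F)OCC(F)(F)F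
A6 | alternative 3 | ten-membered diene with C15 methyl ester cis to C6 | COC(=O)/C1=C\[C@@H](OCc2ccc(OC)cc2)[C@H](CCOCc2ccc(OC)cc2)[C@@H](O[Si](C)(C)C(C)(C)C)C/C(C)=C/CC1
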